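## Retrosynthetic overview

1. Target ⇐ all-β 4,6,8-triol + vanillic acid (Mitsunobu; inversion at C6 places the ester α).
2. Triol ⇐ 4β-hydroxy-dauca-2,7-dien-6-one by syn-1,3 reduction, OH-directed epoxidation of C7=C8 and hydride opening; the enone ⇐ i-Pr addition to a silyloxy trienone, then unmasking.
3. Hydroazulene core ⇐ acyclic siloxyvinyl diazo ketone carrying an (E,E)-diene, by Rh-carbenoid cyclopropanation followed by divinylcyclopropane Cope rearrangement in one flask.
4. Diazo ketone ⇐ acetylacetone dianion + (2E,4E)-dienyl bromide ⇐ crotonaldehyde + stabilised ylide.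
5. Ring order: cyclopropane and five-membered ring form together, then the seven-membered ring by [3,3] shift in the same operation (the cyclopropane is consumed).

Convention: names use daucane locants (ring C1–C10; C1 = ring-fusion carbon bearing methyl C15, C4 = i-Pr carbinol, C5 = ring-fusion CH, C6 = ester carbinol, C8 bears methyl C14); β = the face of C15, α = the opposite face.

The route is written for the Rh2(PTAD)4 enantiomer that gives the (1S) series drawn in step 7.

## Route

Step 1
Reactants: 1 (E)-but-2-enal; 2 ethyl 2-(triphenyl-λ5-phosphanylidene)propanoate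
Product: 3 ethyl (2E,4E)-2-methylhexa-2,4-dienoate
Conditions: CH2Cl2, 23 °C, 16 h
Reagents that add atoms: none
Why: Wittig olefination with a stabilised α-methyl ylide gives the (2E)-trisubstituted alkene selectively and keeps the (4E) geometry of the enal.

Step 2
Reactants: 3 ethyl (2E,4E)-2-methylhexa-2,4-dienoate
Product: 4 (2E,4E)-2-methylhexa-2,4-dien-1-ol
Conditions: DIBAL-H (2.2 equiv), CH2Cl2, −78 → 0 °C; Rochelle salt work-up
Reagents that add atoms: none
Why: DIBAL-H 1,2-reduction of the conjugated ester to the allylic alcohol leaves the diene untouched.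

Step 3
Reactants: 4 (2E,4E)-2-methylhexa-2,4-dien-1-ol
Product: 5 (2E,4E)-1-bromo-2-methylhexa-2,4-diene
Conditions: PBr3 (0.4 equiv), Et2O, −20 °C; used crude
Reagents that add atoms: phosphorus tribromide, BrP(Br)Br
Why: SN2-type bromination of the primary allylic alcohol at low temperature retains both alkene geometries.

Step 4
Reactants: 6 pentane-2,4-dione; 5 (2E,4E)-1-bromo-2-methylhexa-2,4-diene
Product: 7 (7E,9E)-7-methylundeca-7,9-diene-2,4-dione
Conditions: 6 (1.2 equiv), LDA (2.4 equiv), THF, 0 °C; then 5, −78 → 0 °C; AcOH quench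
Reagents that add atoms: none
Why: Hauser dianion alkylation, in which the more basic terminal carbanion of the acetylacetone dianion displaces the allylic bromide by SN2 so that C–C bond formation occurs only at the methyl terminus.

Step 5
Reactants: 7 (7E,9E)-7-methylundeca-7,9-diene-2,4-dione
Product: 8 (7E,9E)-3-diazo-7-methylundeca-7,9-diene-2,4-dione
Conditions: p-ABSA (1.1 equiv), Et3N, MeCN, 0 → 23 °C
Reagents that add atoms: 4-acetamidobenzenesulfonyl azide, CC(=O)Nc1ccc(cc1)S(=O)(=O)N=[N+]=[N-]
Why: Regitz diazo transfer to the doubly activated methylene of the 1,3-diketone.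

Step 6
Reactants: 8 (7E,9E)-3-diazo-7-methylundeca-7,9-diene-2,4-dione
Product: 9 (7E,9E)-2-[(tert-butyldimethylsilyl)oxy]-3-diazo-7-methylundeca-1,7,9-trien-4-one
Conditions: TBSOTf (1.1 equiv), Et3N (1.5 equiv), CH2Cl2, 0 °C
Reagents that add atoms: tert-butyldimethylsilyl trifluoromethanesulfonate, CC(C)(C)[Si](C)(C)OS(=O)(=O)C(F)(F)F
Why: Soft enolisation and O-silylation of the diazo diketone occur at the unhindered acetyl CH3 in preference to the internal CH2, giving a siloxyvinyl diazo ketone (donor/acceptor carbene precursor).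

Step 7
Reactants: 9 (7E,9E)-2-[(tert-butyldimethylsilyl)oxy]-3-diazo-7-methylundeca-1,7,9-trien-4-one
Product: 12 (1S)-6-[(tert-butyldimethylsilyl)oxy]-11,12,13-trinordauca-5,7-dien-4-one, via cis-divinylcyclopropane ketone 10 (not isolated), via 5,9-dienone 11 (not isolated)
Conditions: Rh2(PTAD)4 (1 mol %, enantiomer chosen for (1S)-12), PhCF3, slow addition of 9, 0 → 23 °C; then 100 °C, 4 h; then RuHCl(CO)(PPh3)3 (5 mol %), 100 °C, 6 h
Reagents that add atoms: none
Why: Proposed new method: the chiral Rh(II) siloxyvinylcarbenoid cyclopropanates the proximal trisubstituted (E)-alkene through a five-membered-ring-forming transition state (C1 set by catalyst control; propenyl, methyl and siloxyvinyl end up cis on the cyclopropane), the cis-divinylcyclopropane then undergoes a boat Cope rearrangement on heating so that the five- and seven-membered rings arise in one operation (the outer methyl gives a transient 14-Me α centre), and the added Ru hydride moves C9=C10 into conjugation, which erases that centre; the closest known chemistry is the tandem cyclopropanation/Cope (formal [4+3]) reaction of vinyldiazo compounds with dienes, including intramolecular cases and Rh2(PTAD)4-controlled siloxyvinylcarbenoids, followed by a standard Ru–H alkene isomerisation.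

Step 8
Reactants: 12 (1S)-6-[(tert-butyldimethylsilyl)oxy]-11,12,13-trinordauca-5,7-dien-4-one
Product: 14 (1S)-6-[(tert-butyldimethylsilyl)oxy]-11,12,13-trinordauca-2,5,7-trien-4-one, via trimethylsilyl dienol ether 13 (not isolated)
Conditions: LDA (1.1 equiv), THF, −78 °C; TMSCl; then Pd(OAc)2 (1.05 equiv), MeCN, 23 °C
Reagents that add atoms: none
Why: Saegusa–Ito dehydrogenation, in which kinetic α′-deprotonation at C3 of the vinylogous silyl ester, O-silylation and Pd(II)-mediated β-hydride elimination install C2=C3, the only position available because C1 is quaternary.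

Step 9
Reactants: 14 (1S)-6-[(tert-butyldimethylsilyl)oxy]-11,12,13-trinordauca-2,5,7-trien-4-one
Product: 15 (1S,4S)-6-[(tert-butyldimethylsilyl)oxy]dauca-2,5,7-trien-4β-ol
Conditions: i-PrMgCl (1.5 equiv), CeCl3 (1.6 equiv), THF, −78 °C; pH 7 buffer; used crude
Reagents that add atoms: isopropylmagnesium chloride, CC(C)[Mg]Cl
Why: Organocerium 1,2-addition to the cross-conjugated ketone (no enolisation, no conjugate addition) from the α-face, opposite the angular C15 methyl, gives the 4β-OH/4α-i-Pr carbinol.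

Step 10
Reactants: 15 (1S,4S)-6-[(tert-butyldimethylsilyl)oxy]dauca-2,5,7-trien-4β-ol
Product: 16 (1S,4S,5R)-4β-hydroxy-5α-dauca-2,7-dien-6-one
Conditions: TBAF/AcOH (1:1, 1.2 equiv), THF, −20 → 0 °C
Reagents that add atoms: none
Why: Fluoride cleavage of the silyl dienol ether and C5-protonation of the dienolate unveil the conjugated C6 enone, and the epimerisable C5 centre is expected to settle as the trans-fused isomer (seven-ring ketone α to the fusion, C6 anti to the i-Pr group).

Step 11
Reactants: 16 (1S,4S,5R)-4β-hydroxy-5α-dauca-2,7-dien-6-one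
Product: 18 (1S,4S,5S,6R)-5α-dauca-2,7-diene-4β,6β-diol, via diethylboron chelate 17 (not isolated)
Conditions: Et2BOMe (1.2 equiv), THF/MeOH 4:1, −78 °C; NaBH4 (1.5 equiv); MeOH co-evaporation
Reagents that add atoms: none
Why: Narasaka–Prasad reduction, in which external hydride adds 1,2 to the boron chelate of the β-hydroxy enone and gives the 1,3-syn (4β,6β) diol.

Step 12
Reactants: 18 (1S,4S,5S,6R)-5α-dauca-2,7-diene-4β,6β-diol
Product: 19 (1S,4S,5S,6S,7S,8R)-7β,8β-epoxy-5α-dauc-2-ene-4β,6β-diol
Conditions: VO(acac)2 (5 mol %), t-BuOOH (1.2 equiv), CH2Cl2, 0 °C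
Reagents that add atoms: tert-butyl hydroperoxide, CC(C)(C)OO
Why: Vanadium-catalysed hydroxyl-directed epoxidation delivers oxygen to the trisubstituted C7=C8 alkene syn to the allylic 6β-OH, faster than to the hindered disubstituted C2=C3 alkene.

Step 13
Reactants: 19 (1S,4S,5S,6S,7S,8R)-7β,8β-epoxy-5α-dauc-2-ene-4β,6β-diol
Product: 20 (1S,4S,5S,6R,8R)-5α-dauc-2-ene-4β,6β,8β-triol
Conditions: LiAlH4 (4 equiv), THF, 0 → 40 °C; Fieser work-up
Reagents that add atoms: none
Why: Hydride opens the trisubstituted epoxide by SN2 attack at the secondary C7, so the C8–O bond is untouched and the 8β tertiary alcohol (14-Me α) results.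

Step 14
Reactants: 20 (1S,4S,5S,6R,8R)-5α-dauc-2-ene-4β,6β,8β-triol; 21 4-hydroxy-3-methoxybenzoic acid
Product: 22 (1S,4S,5S,6S,8R)-6α-(4-hydroxy-3-methoxybenzoyloxy)-5α-dauc-2-ene-4β,8β-diol
Conditions: 21 (1.5 equiv), PPh3 (2 equiv), DIAD (2 equiv), THF/PhMe, 0 → 40 °C
Reagents that add atoms: none
Why: Mitsunobu esterification, in which only the secondary C6–OH is activated and is displaced with inversion by the carboxylate of the acid (the less acidic phenol and the tertiary alcohols do not react), giving the 6α-ester.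

## Compound list

1 | (E)-but-2-enal (crotonaldehyde) | C/C=C/C=O | starting material
2 | ethyl 2-(triphenyl-λ5-phosphanylidene)propanoate | CCOC(=O)C(C)=P(c1ccccc1)(c1ccccc1)c1ccccc1 | starting material
3 | ethyl (2E,4E)-2-methylhexa-2,4-dienoate | CCOC(=O)/C(C)=C/C=C/C | intermediate
4 | (2E,4E)-2-methylhexa-2,4-dien-1-ol | OC/C(C)=C/C=C/C | intermediate
5 | (2E,4E)-1-bromo-2-methylhexa-2,4-diene | BrC/C(C)=C/C=C/C | intermediate
6 | pentane-2,4-dione (acetylacetone) | CC(=O)CC(C)=O | starting material
7 | (7E,9E)-7-methylundeca-7,9-diene-2,4-dione | CC(=O)CC(=O)CC/C(C)=C/C=C/C | intermediate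
8 | (7E,9E)-3-diazo-7-methylundeca-7,9-diene-2,4-dione | CC(=O)C(=[N+]=[N-])C(=O)CC/C(C)=C/C=C/C | intermediate
9 | (7E,9E)-2-[(tert-butyldimethylsilyl)oxy]-3-diazo-7-methylundeca-1,7,9-trien-4-one | C=C(O[Si](C)(C)C(C)(C)C)C(=[N+]=[N-])C(=O)CC/C(C)=C/C=C/C | intermediate
10 | (1S,5R,6R)-1-{1-[(tert-butyldimethylsilyl)oxy]ethenyl}-5-methyl-6-[(1E)-prop-1-en-1-yl]bicyclo[3.1.0]hexan-2-one (6-exo-propenyl, cis to the 5-methyl and the 1-siloxyvinyl groups) | O=C1CC[C@]2(C)[C@@H](/C=C/C)[C@]12C(O[Si](C)(C)C(C)(C)C)=C | intermediate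
11 | (1R,8R)-6-[(tert-butyldimethylsilyl)oxy]-11,12,13-trinordauca-5,9-dien-4-one (15-Me β, 14-Me α) | O=C1CC[C@]2(C)C=C[C@H](C)CC(O[Si](C)(C)C(C)(C)C)=C12 | intermediate
12 | (1S)-6-[(tert-butyldimethylsilyl)oxy]-11,12,13-trinordauca-5,7-dien-4-one | O=C1CC[C@]2(C)CCC(C)=CC(O[Si](C)(C)C(C)(C)C)=C12 | intermediate
13 | (1S)-6-[(tert-butyldimethylsilyl)oxy]-4-[(trimethylsilyl)oxy]-11,12,13-trinordauca-3,5,7-triene | C[Si](C)(C)OC1=CC[C@]2(C)CCC(C)=CC(O[Si](C)(C)C(C)(C)C)=C12 | intermediate
14 | (1S)-6-[(tert-butyldimethylsilyl)oxy]-11,12,13-trinordauca-2,5,7-trien-4-one | O=C1C=C[C@]2(C)CCC(C)=CC(O[Si](C)(C)C(C)(C)C)=C12 | intermediate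
15 | (1S,4S)-6-[(tert-butyldimethylsilyl)oxy]dauca-2,5,7-trien-4β-ol (4α-i-Pr) | C12=C(O[Si](C)(C)C(C)(C)C)C=C(C)CC[C@@]1(C)C=C[C@@]2(O)C(C)C | intermediate
16 | (1S,4S,5R)-4β-hydroxy-5α-dauca-2,7-dien-6-one (trans-fused) | O=C1C=C(C)CC[C@@]2(C)C=C[C@@](O)(C(C)C)[C@H]12 | intermediate
17 | 4-O-(diethylboryl) derivative of 16 (boron chelated by the C6 carbonyl) | O=C1C=C(C)CC[C@@]2(C)C=C[C@@](OB(CC)CC)(C(C)C)[C@H]12 | intermediate
18 | (1S,4S,5S,6R)-5α-dauca-2,7-diene-4β,6β-diol | O[C@@H]1C=C(C)CC[C@@]2(C)C=C[C@@](O)(C(C)C)[C@H]12 | intermediate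
19 | (1S,4S,5S,6S,7S,8R)-7β,8β-epoxy-5α-dauc-2-ene-4β,6β-diol | O[C@@H]1[C@@H]3O[C@]3(C)CC[C@@]2(C)C=C[C@@](O)(C(C)C)[C@H]12 | intermediate
20 | (1S,4S,5S,6R,8R)-5α-dauc-2-ene-4β,6β,8β-triol | O[C@@H]1C[C@](C)(O)CC[C@@]2(C)C=C[C@@](O)(C(C)C)[C@H]12 | intermediate
21 | 4-hydroxy-3-methoxybenzoic acid (vanillic acid) | COc1cc(C(=O)O)ccc1O | starting material
22 | (1S,4S,5S,6S,8R)-6α-(4-hydroxy-3-methoxybenzoyloxy)-5α-dauc-2-ene-4β,8β-diol, i.e. (3S,3aS,4S,6R,8aS)-3,6-dihydroxy-6,8a-dimethyl-3-(propan-2-yl)-3,3a,4,5,6,7,8,8a-octahydroazulen-4-yl 4-hydroxy-3-methoxybenzoate (CNP0113302.1) | COc1cc(C(=O)O[C@H]2C[C@](C)(O)CC[C@@]3(C)C=C[C@@](O)(C(C)C)[C@H]23)ccc1O | target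

## Step count and risk

Total step count: 14. Longest linear sequence: 14 (1 → 22).

The three steps most likely to fail are steps 7, 10 and 14.

Step 7. Asymmetric induction by a chiral Rh(II) catalyst in an intramolecular cyclopropanation of a vinyl diazo ketone is untested. The cyclopropane 10 also carries a methyl group syn to both vinyl groups, which slows the boat Cope rearrangement and allows a competing homo-1,5-hydrogen shift. The fallback gives up catalyst control and separates the events. It sets out from 9 with achiral Rh2(esp)2 at 0 °C and isolates racemic 10. This is rearranged on its own by short heating (PhMe, 110 °C, or microwave) and isomerised with the Ru hydride as before. The enantiomers of 12 are then separated by preparative chromatography on a chiral stationary phase. The route is re-entered at 12 and no new compound is made.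

Step 10. The β-hydroxy enone 16 can dehydrate or undergo retro-aldol cleavage, and kinetic protonation at C5 may give the cis-fused epimer. Neither can be corrected with base while the C4 hydroxyl is free. The fallback sets out from 15. Deprotonation (KHMDS, THF, −78 → −20 °C) triggers a 1,5 O→O silyl transfer from the dienol ether oxygen to the tertiary alkoxide. Protonation (AcOH) then gives 4β-[(tert-butyldimethylsilyl)oxy]-5α-dauca-2,7-dien-6-one F1. Its C5 centre can be equilibrated safely with DBU to the trans-fused isomer. HF·pyridine then removes the silyl group, and the route is re-entered at 16.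

Step 14. Mitsunobu displacement at the hindered, axial C6 carbinol flanked by two tertiary alcohols may give elimination instead of inversion. The fallback replaces the inversion by an oxidation/directed-reduction sequence and sets out from 20. Dess–Martin oxidation of the only secondary alcohol gives 4β,8β-dihydroxy-5α-dauc-2-en-6-one F2. Evans–Saksena reduction (Me4NBH(OAc)3, AcOH/MeCN), with hydride delivered internally from the β-face by either tertiary hydroxyl, gives 5α-dauc-2-ene-4β,6α,8β-triol F3. EDC/DMAP acylation of its only secondary hydroxyl with commercial 4-acetoxy-3-methoxybenzoic acid gives 6α-(4-acetoxy-3-methoxybenzoyloxy)-5α-dauc-2-ene-4β,8β-diol F4. K2CO3/MeOH at 0 °C cleaves the phenolic acetate, and the route ends at 22.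

Further compounds
F0 | step 7 | none | none
F1 | step 10 | 4β-[(tert-butyldimethylsilyl)oxy]-5α-dauca-2,7-dien-6-one | O=C1C=C(C)CC[C@@]2(C)C=C[C@@](O[Si](C)(C)C(C)(C)C)(C(C)C)[C@H]12
F2 | step 14 | 4β,8β-dihydroxy-5α-dauc-2-en-6-one | O=C1C[C@](C)(O)CC[C@@]2(C)C=C[C@@](O)(C(C)C)[C@H]12
F3 | step 14 | 5α-dauc-2-ene-4β,6α,8β-triol | O[C@H]1C[C@](C)(O)CC[C@@]2(C)C=C[C@@](O)(C(C)C)[C@H]12
F4 | step 14 | 6α-(4-acetoxy-3-methoxybenzoyloxy)-5α-dauc-2-ene-4β,8β-diol | COc1cc(C(=O)O[C@H]2C[C@](C)(O)CC[C@@]3(C)C=C[C@@](O)(C(C)C)[C@H]23)ccc1OC(C)=O
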